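I reckoned per molecule and per minute. A left-handed substrate and a right-handed substrate in one flask meet the same [partner], so if each reacts once with partner, the ratio of their chances stays the same however [partner] moves.

the same everywhere: racemization catalyst 50 mM; added ligand 240 mM
- south-east: left-handed substrate 0.67 M; right-handed substrate 0.67 M; partner 2.5 M; run made earlier
- flask: left-handed substrate 1.0 M; right-handed substrate 1.0 M; partner 2.50 M; time 80 min

south-east run (percent of the left-handed substrate and right-handed substrate together charged)

| time / min | left-handed product / % | right-handed product / % | left-handed substrate / % |
|---|---|---|---|
| 25.0 | 17.1 | 2.3 | 32.6 |
| 50.0 | 25.2 | 3.3 | 24.9 |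
| 80.0 | 31.3 | 5.4 | 20.6 |
| 90.0 | 31.0 | 4.7 | 18.1 |

(scatter of a reading: 0.5 percentage points)

- left-handed product and right-handed product together, in percent of the left-handed substrate and right-handed substrate charged together, at 80 min
- excess of left-handed product over right-handed product in the product at 80 min
- whether the exchange between left-handed substrate and right-handed substrate keeps pace with the reaction: how far the product's excess at 80 min gets from its value without exchange to its value with instant exchange (above 80% keeps pace, below 20% hardly takes part, else lags behind)

- partner is single-handed; left-handed substrate and right-handed substrate are mirror images of each other, charged as a racemate, each of them at the stated concentration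
- an excess is the difference of the two amounts in percent of their sum
- an excess is below zero if the other one leads
- the handed part of partner does not stay in what it makes, so the products of the two hands are mirror images too

I read that ratio from the south-east run as the selectivity factor, the chance per molecule of the left-handed substrate being taken over that of the right-handed one: 9.22. This is the ratio of the summed logarithms of what remained of each hand, a reading with its scatter, and I took the right-handed remainder from the right-handed product.

The bench rule says the product's excess is (s − 1)/(s + 1), here 80.4%, and instant exchange would hold it there by keeping the two substrates equal. But the odds at the fork are s times [left-handed substrate]/[right-handed substrate], and in the south-east run that ratio had reached 0.462 at 80.0 min, so the rule had stopped working.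

Left-handed substrate plus left-handed product averaged 50.2% in the south-east run, within the scatter of 0.5 percentage points of the 50.0% charged, so I let no molecule cross. Then a remainder f of the left-handed substrate leaves f to the power 1/s of the right-handed one. The flask has the south-east charge of partner but more substrate, and I assumed the same f, 41.2%. That gave me 34.0% of product at an excess of 73.0%.

The forecast said 37% at 72%, and that exchange hardly takes part: "Almost nothing has crossed over from the right-handed substrate". Its yield stood above mine.

    partner + left-handed substrate → left-handed product (k = 1.43 × 10⁻⁴ M⁻¹ s⁻¹)
    partner + right-handed substrate → right-handed product (k = 1.40 × 10⁻⁵ M⁻¹ s⁻¹)
    left-handed substrate + racemization catalyst ⇌ right-handed substrate + racemization catalyst, rate k3*[racemization catalyst]*[left-handed substrate] forward; the back reaction follows from the equilibrium constant (k = 0.00147 M⁻¹ s⁻¹)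
    racemization catalyst + added ligand ⇌ idle complex, settled at all times (K = 11.6 M⁻¹)
    partner → decomposed reagent (k = 1.93 × 10⁻⁴ s⁻¹)
    partner + racemization catalyst → spent catalyst (k = 4.87 × 10⁻⁴ M⁻¹ s⁻¹)

The flask gave 33.7% at an excess of 75.5%, and exchange hardly takes part, getting 4.3% of the way. With exchange struck out, the excess stood at 75.2%. The flask kept 43% of its left-handed substrate, and s turns that remainder into an excess of 73.3%, lower than the flask's. The neighbour flask with 0.62 M of partner kept 82%, for which s gives 78.8%, and that flask stood at 80.7%.

Readings and results are simulated for substances that don't exist; scatter was added.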